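**Retrosynthetic overview**
- The target is reached from 3,5,7-tri-O-benzyl-3'-O-(triisopropylsilyl)tamarixetin by hydrogenolysis, sulfation of O3 and O7 (the hydrogen-bonded 5-OH is left free) and fluoride desilylation of O3'.
- Key disconnection C4–C4a: C4a of ring A lies ortho to the O1 and O5 carbons and para to the O7 carbon, so it is the most nucleophilic arene carbon, and C4 is an acyl carbon. Ring C is therefore closed by intramolecular Friedel–Crafts acylation of a 3-aryloxy-2-benzyloxyacrylic acid.
- The acrylic acid comes from its methyl ester, whose O1–C2 bond is made by palladium-catalysed C–O coupling of an enol triflate with 3,5-bis(benzyloxy)phenol.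
- The enol triflate comes from a β-keto ester, whose C2–C3 bond is made by Claisen acylation of methyl benzyloxyacetate with silylated isovanilloyl chloride.
- Ring order: rings A and B are bought intact; ring C is the only ring formed (step 7).

Key step: step 7

Assumption: the aryl hydrogen sulfates are drawn and counted in the neutral acid form of the target, although they are handled as ammonium salts; the acid form is released at the end by brief cold cation exchange and should be neutralised (dipotassium salt) for storage.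

**Step 1**
Reactants: 1 isovanillic acid
Product: 3 4-methoxy-3-[(triisopropylsilyl)oxy]benzoic acid, via doubly silylated silyl ester 2 (not isolated)
Conditions: TIPSCl (2.3 equiv), imidazole, DMF, rt; then K2CO3, THF/H2O, rt; 1 M HCl to pH 3
Reagents that add atoms: triisopropylsilyl chloride, CC(C)[Si](Cl)(C(C)C)C(C)C
Why: Silylation of phenol and carboxyl with a silyl chloride and imidazole, followed by selective basic hydrolysis of the far more labile silyl ester, should leave the hindered aryl silyl ether in place.

**Step 2**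
Reactants: 3 4-methoxy-3-[(triisopropylsilyl)oxy]benzoic acid
Product: 4 4-methoxy-3-[(triisopropylsilyl)oxy]benzoyl chloride
Conditions: (COCl)2, DMF (cat.), CH2Cl2, 0 °C to rt; evaporate, use crude
Reagents that add atoms: oxalyl chloride, O=C(Cl)C(=O)Cl
Why: DMF-catalysed (Vilsmeier-type) conversion of a carboxylic acid into its chloride is routine and is tolerated by aryl triisopropylsilyl ethers.

**Step 3**
Reactants: 5 methyl 2-(benzyloxy)acetate; 4 4-methoxy-3-[(triisopropylsilyl)oxy]benzoyl chloride
Product: 6 methyl 2-(benzyloxy)-3-{4-methoxy-3-[(triisopropylsilyl)oxy]phenyl}-3-oxopropanoate (racemic)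
Conditions: 5 (2.1 equiv), LiN(SiMe3)2 (2.1 equiv), THF, −78 °C; then 4, −78 °C; AcOH quench
Reagents that add atoms: none
Why: Crossed Claisen C-acylation of the lithium enolate of a glycolate ester with an aroyl chloride, in which the second equivalent of enolate deprotonates the more acidic β-keto ester and so prevents over-acylation, should form the C2–C3 bond.

**Step 4**
Reactants: 6 methyl 2-(benzyloxy)-3-{4-methoxy-3-[(triisopropylsilyl)oxy]phenyl}-3-oxopropanoate
Product: 7 methyl (E)-2-(benzyloxy)-3-{4-methoxy-3-[(triisopropylsilyl)oxy]phenyl}-3-[(trifluoromethylsulfonyl)oxy]acrylate (OTf cis to the ester; a minor Z isomer may accompany it)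
Conditions: NaH, THF, 0 °C; then PhNTf2, 0 °C to rt
Reagents that add atoms: N-phenylbis(trifluoromethanesulfonimide), O=S(=O)(N(c1ccccc1)S(=O)(=O)C(F)(F)F)C(F)(F)F
Why: O-sulfonylation of the chelated sodium enolate of a β-keto ester by a triflimide is the standard route to enol triflates and should place the triflate cis to the ester, although the geometry is not critical later.

**Step 5**
Reactants: 7 enol triflate; 8 3,5-bis(benzyloxy)phenol
Product: 9 methyl (E)-2-(benzyloxy)-3-[3,5-bis(benzyloxy)phenoxy]-3-{4-methoxy-3-[(triisopropylsilyl)oxy]phenyl}acrylate (ester cis to aryloxy; a minor Z isomer may accompany it)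
Conditions: 8 (1.2 equiv), Pd2(dba)3 (2.5 mol %), 2-(di-tert-butylphosphino)biphenyl (7.5 mol %), K3PO4, toluene, 80 °C
Reagents that add atoms: none
Why: Palladium-catalysed C–O cross-coupling of an enol triflate with a phenol (Buchwald–Hartwig-type etherification; oxidative addition of zerovalent palladium to the vinyl C–OTf bond, exchange of triflate for phenoxide, then C–O reductive elimination from divalent palladium, favoured by the bulky phosphine and the electron-poor β-acrylate carbon) should form the O1–C2 bond with retention of geometry, whereas uncatalysed phenoxide would attack sulfur of the triflate or stall at the crowded, donor-substituted β-carbon.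

**Step 6**
Reactants: 9 methyl (E)-2-(benzyloxy)-3-[3,5-bis(benzyloxy)phenoxy]-3-{4-methoxy-3-[(triisopropylsilyl)oxy]phenyl}acrylate
Product: 10 (E)-2-(benzyloxy)-3-[3,5-bis(benzyloxy)phenoxy]-3-{4-methoxy-3-[(triisopropylsilyl)oxy]phenyl}acrylic acid (carboxyl cis to aryloxy)
Conditions: Me3SnOH (excess), ClCH2CH2Cl, 80 °C; then cold 0.5 M HCl wash
Reagents that add atoms: trimethyltin hydroxide, C[Sn](C)(C)O
Why: Near-neutral ester hydrolysis with trimethyltin hydroxide should free the acid without the hydroxide that would threaten the aryl silyl ether and without the carbocations that an acid-labile ester would release onto the trioxygenated ring.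

**Step 7**
Reactants: 10 (E)-2-(benzyloxy)-3-[3,5-bis(benzyloxy)phenoxy]-3-{4-methoxy-3-[(triisopropylsilyl)oxy]phenyl}acrylic acid
Product: 12 3,5,7-tri-O-benzyl-3'-O-(triisopropylsilyl)tamarixetin, via mixed trifluoroacetic anhydride 11 (not isolated)
Conditions: (CF3CO)2O (1.5 equiv), CH2Cl2, 0 °C to rt
Reagents that add atoms: none
Why: (CF3CO)2O converts the acid into mixed anhydride 11, an acylium equivalent, which is attacked by the ring A carbon ortho to the ether oxygen (the future C4a), and loss of a proton from the arenium ion gives the C4 ketone. The closest known reaction type is the acid-mediated cyclisation of 3-aryloxyacrylic acids (β-aryloxycinnamic acids) to chromones and flavones, an intramolecular Friedel–Crafts acylation. Ring C closes as a six-membered ring in the 6-exo-trig mode at the acyl carbon by electrophilic aromatic substitution. No stereocentre is formed. The step needs site selectivity and the right alkene geometry: the two ortho carbons of the symmetric 3,5-bis(benzyloxy)phenoxy ring are equivalent and, being ortho/para to three oxygens, should outcompete ring B (which could only give a strained indenone) and the benzyl rings, while the CF3CO2H set free protonates C3 reversibly so that the enol ether isomers interconvert and drain through the one with carboxyl cis to aryloxy. Because the attacked carbon is so electron-rich, no strong Lewis acid is needed, so the benzyl ethers and the aryl silyl ether should survive.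

**Step 8**
Reactants: 12 3,5,7-tri-O-benzyl-3'-O-(triisopropylsilyl)tamarixetin
Product: 13 3,5,7-trihydroxy-2-{4-methoxy-3-[(triisopropylsilyl)oxy]phenyl}-4H-chromen-4-one (3'-O-(triisopropylsilyl)tamarixetin)
Conditions: H2 (1 atm), Pd/C, THF/EtOAc, rt
Reagents that add atoms: none
Why: Hydrogenolysis of aryl benzyl ethers over palladium on carbon should free O3, O5 and O7, while the C2=C3 bond of the flavonol (part of a vinylogous ester) and the aryl silyl ether are not reduced.

**Step 9**
Reactants: 13 3'-O-(triisopropylsilyl)tamarixetin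
Product: 14 3'-O-(triisopropylsilyl) derivative of the target (handled as its bis(triethylammonium) salt)
Conditions: SO3·NMe3 (excess), Et3N, DMF, 50 °C
Reagents that add atoms: sulfur trioxide–trimethylamine complex, C[N+](C)(C)S(=O)(=O)[O-]
Why: O-Sulfation of phenols with an SO3–amine complex should take place at the acidic 7-OH and the enolic 3-OH, whereas the 5-OH, held in a hydrogen bond to the peri C4 carbonyl, stays free and O3' is blocked by silicon.

**Step 10**
Reactants: 14 3'-O-(triisopropylsilyl) derivative of the target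
Product: 15 target (CNP0574123.0)
Conditions: Bu4NF, AcOH, THF, 0 °C to rt; then Dowex 50WX8 (H+ form), aq. MeOH, 0 °C, lyophilise
Reagents that add atoms: none
Why: Fluoride cleavage of the aryl silyl ether, driven by the strong Si–F bond and buffered with acetic acid, should free O3' without touching the sulfate monoesters, which are inert to fluoride and stable under non-acidic conditions.

**Compound list**
1 | isovanillic acid (3-hydroxy-4-methoxybenzoic acid) | COc1ccc(C(=O)O)cc1O | starting material
2 | triisopropylsilyl 4-methoxy-3-[(triisopropylsilyl)oxy]benzoate | COc1ccc(C(=O)O[Si](C(C)C)(C(C)C)C(C)C)cc1O[Si](C(C)C)(C(C)C)C(C)C | intermediate (not isolated)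
3 | 4-methoxy-3-[(triisopropylsilyl)oxy]benzoic acid | COc1ccc(C(=O)O)cc1O[Si](C(C)C)(C(C)C)C(C)C | intermediate
4 | 4-methoxy-3-[(triisopropylsilyl)oxy]benzoyl chloride | COc1ccc(C(=O)Cl)cc1O[Si](C(C)C)(C(C)C)C(C)C | intermediate
5 | methyl 2-(benzyloxy)acetate | COC(=O)COCc1ccccc1 | starting material
6 | methyl 2-(benzyloxy)-3-{4-methoxy-3-[(triisopropylsilyl)oxy]phenyl}-3-oxopropanoate (racemic) | COC(=O)C(OCc1ccccc1)C(=O)c1ccc(OC)c(O[Si](C(C)C)(C(C)C)C(C)C)c1 | intermediate
7 | methyl (E)-2-(benzyloxy)-3-{4-methoxy-3-[(triisopropylsilyl)oxy]phenyl}-3-[(trifluoromethylsulfonyl)oxy]acrylate | COC(=O)/C(OCc1ccccc1)=C(\OS(=O)(=O)C(F)(F)F)c1ccc(OC)c(O[Si](C(C)C)(C(C)C)C(C)C)c1 | intermediate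
8 | 3,5-bis(benzyloxy)phenol | Oc1cc(OCc2ccccc2)cc(OCc2ccccc2)c1 | starting material
9 | methyl (E)-2-(benzyloxy)-3-[3,5-bis(benzyloxy)phenoxy]-3-{4-methoxy-3-[(triisopropylsilyl)oxy]phenyl}acrylate | COC(=O)/C(OCc1ccccc1)=C(\Oc1cc(OCc2ccccc2)cc(OCc2ccccc2)c1)c1ccc(OC)c(O[Si](C(C)C)(C(C)C)C(C)C)c1 | intermediate
10 | (E)-2-(benzyloxy)-3-[3,5-bis(benzyloxy)phenoxy]-3-{4-methoxy-3-[(triisopropylsilyl)oxy]phenyl}acrylic acid (carboxyl cis to aryloxy) | OC(=O)/C(OCc1ccccc1)=C(\Oc1cc(OCc2ccccc2)cc(OCc2ccccc2)c1)c1ccc(OC)c(O[Si](C(C)C)(C(C)C)C(C)C)c1 | intermediate (key-step precursor)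
11 | mixed anhydride of 10 with trifluoroacetic acid | O=C(OC(=O)C(F)(F)F)/C(OCc1ccccc1)=C(\Oc1cc(OCc2ccccc2)cc(OCc2ccccc2)c1)c1ccc(OC)c(O[Si](C(C)C)(C(C)C)C(C)C)c1 | intermediate (not isolated)
12 | 3,5,7-tris(benzyloxy)-2-{4-methoxy-3-[(triisopropylsilyl)oxy]phenyl}-4H-chromen-4-one (3,5,7-tri-O-benzyl-3'-O-(triisopropylsilyl)tamarixetin) | O=c1c(OCc2ccccc2)c(-c2ccc(OC)c(O[Si](C(C)C)(C(C)C)C(C)C)c2)oc2cc(OCc3ccccc3)cc(OCc3ccccc3)c12 | intermediate (key-step product)
13 | 3,5,7-trihydroxy-2-{4-methoxy-3-[(triisopropylsilyl)oxy]phenyl}-4H-chromen-4-one | O=c1c(O)c(-c2ccc(OC)c(O[Si](C(C)C)(C(C)C)C(C)C)c2)oc2cc(O)cc(O)c12 | intermediate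
14 | 3'-O-(triisopropylsilyl) derivative of the target | COc1ccc(-c2oc3cc(OS(=O)(=O)O)cc(O)c3c(=O)c2OS(=O)(=O)O)cc1O[Si](C(C)C)(C(C)C)C(C)C | intermediate
15 | target | COc1ccc(-c2oc3cc(OS(=O)(=O)O)cc(O)c3c(=O)c2OS(=O)(=O)O)cc1O | target

**Totals**
Total step count: 10. Longest linear sequence: 10 steps (1 to 15); 5 and 8 enter as purchased materials.

**Steps most likely to fail**

1. Step 7 (key step). The acyl carbon is deactivated by vinylogous donation from the aryloxy oxygen, so ring closure may be slow. Intermolecular C-trifluoroacetylation of the electron-rich ring, or acid-induced loss of benzyl groups before closure, could then compete. The fallback closes ring C through the O1–C2 bond instead (Baker–Venkataraman route) and sets out from 4.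
   - Acid chloride 4 acylates commercial 1-[2,4-bis(benzyloxy)-6-hydroxyphenyl]ethanone (pyridine, DMAP) to give the aryl ester 2-acetyl-3,5-bis(benzyloxy)phenyl 4-methoxy-3-[(triisopropylsilyl)oxy]benzoate F1.
   - LiN(SiMe3)2 in THF should bring about the O-to-C acyl shift to the diketone 1-[2,4-bis(benzyloxy)-6-hydroxyphenyl]-3-{4-methoxy-3-[(triisopropylsilyl)oxy]phenyl}propane-1,3-dione F2.
   - Catalytic p-TsOH in warm toluene should cyclodehydrate it to the flavone 5,7-bis(benzyloxy)-2-{4-methoxy-3-[(triisopropylsilyl)oxy]phenyl}-4H-chromen-4-one F3.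
   - Dimethyldioxirane should epoxidise C2=C3 to the racemic 2,3-epoxide of that flavone F4, which catalytic p-TsOH opens to the flavonol 5,7-bis(benzyloxy)-3-hydroxy-2-{4-methoxy-3-[(triisopropylsilyl)oxy]phenyl}-4H-chromen-4-one F5.
   - Hydrogenolysis as in step 8 brings the route back at 13.

2. Step 5. Triflyl transfer from the enol triflate to the phenoxide (S–O cleavage) may outrun oxidative addition, or C–O reductive elimination may be slow at the crowded vinylpalladium centre. The fallback is a metal-free addition–elimination on a vinyl halide that has no sulfur to attack, and sets out from 6.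
   - The Vilsmeier reagent ((COCl)2, DMF, CH2Cl2, reflux) should convert the ketone of 6 into the vinyl chloride methyl 2-(benzyloxy)-3-chloro-3-{4-methoxy-3-[(triisopropylsilyl)oxy]phenyl}acrylate F6 (E/Z mixture).
   - The potassium phenoxide of 8 (KOtBu) in DMF at 80–100 °C should replace chloride at the β-carbon and bring the route back at 9.

3. Step 9. Sulfation of the hydrogen-bonded, enolic 3-OH may stay incomplete and give salt mixtures that are hard to separate, or base may remove the silyl group and allow sulfation at O3'. The fallback installs both sulfates as neutral, chromatographable diesters and sets out from 13.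
   - 2,2,2-Trichloroethyl chlorosulfate with Et3N and DMAP in THF should give the bis(2,2,2-trichloroethyl sulfate) of 13 at O3 and O7, F7, which can be purified on silica.
   - Zn and HCO2NH4 in MeOH should then remove both trichloroethyl groups reductively and bring the route back at 14.

**Further compounds**
F1 | step 7 | 2-acetyl-3,5-bis(benzyloxy)phenyl 4-methoxy-3-[(triisopropylsilyl)oxy]benzoate | CC(=O)c1c(OCc2ccccc2)cc(OCc2ccccc2)cc1OC(=O)c1ccc(OC)c(O[Si](C(C)C)(C(C)C)C(C)C)c1
F2 | step 7 | 1-[2,4-bis(benzyloxy)-6-hydroxyphenyl]-3-{4-methoxy-3-[(triisopropylsilyl)oxy]phenyl}propane-1,3-dione | O=C(CC(=O)c1ccc(OC)c(O[Si](C(C)C)(C(C)C)C(C)C)c1)c1c(O)cc(OCc2ccccc2)cc1OCc1ccccc1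
F3 | step 7 | 5,7-bis(benzyloxy)-2-{4-methoxy-3-[(triisopropylsilyl)oxy]phenyl}-4H-chromen-4-one | O=c1cc(-c2ccc(OC)c(O[Si](C(C)C)(C(C)C)C(C)C)c2)oc2cc(OCc3ccccc3)cc(OCc3ccccc3)c12
F4 | step 7 | racemic 2,3-epoxide of F3 (5,7-bis(benzyloxy)-2,3-epoxy-2-{4-methoxy-3-[(triisopropylsilyl)oxy]phenyl}chroman-4-one) | O=C1C2OC2(c2ccc(OC)c(O[Si](C(C)C)(C(C)C)C(C)C)c2)Oc2cc(OCc3ccccc3)cc(OCc3ccccc3)c21
F5 | step 7 | 5,7-bis(benzyloxy)-3-hydroxy-2-{4-methoxy-3-[(triisopropylsilyl)oxy]phenyl}-4H-chromen-4-one | O=c1c(O)c(-c2ccc(OC)c(O[Si](C(C)C)(C(C)C)C(C)C)c2)oc2cc(OCc3ccccc3)cc(OCc3ccccc3)c12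
F6 | step 5 | methyl 2-(benzyloxy)-3-chloro-3-{4-methoxy-3-[(triisopropylsilyl)oxy]phenyl}acrylate (E/Z mixture) | COC(=O)C(OCc1ccccc1)=C(Cl)c1ccc(OC)c(O[Si](C(C)C)(C(C)C)C(C)C)c1
F7 | step 9 | 3'-O-(triisopropylsilyl) derivative of the target as its 3,7-bis(2,2,2-trichloroethyl sulfate) | COc1ccc(-c2oc3cc(OS(=O)(=O)OCC(Cl)(Cl)Cl)cc(O)c3c(=O)c2OS(=O)(=O)OCC(Cl)(Cl)Cl)cc1O[Si](C(C)C)(C(C)C)C(C)C
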